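The target is a trans-(2R,3R)-2,3-dihydrofuro[3,2-c]pyran-4-one: a 6-styryl-2-pyranone (ring C) fused at C3a–C7a to a dihydrofuran (ring B) that carries a catechol at C2 and a 4-hydroxy-2-pyranon-6-yl group (ring A) at C3. The key step exploits that C3a and C7a are the α- and β-carbons of ring C: a 3-bromo-4-alkoxy-2-pyranone acts as a hetaryne-like 1,2-dielectrophile, and the O1–C2–C3 unit is an aldol-type β-hydroxyalkyl pyranone that can be metalated at O and C together. In one flask, Pd[P(t-Bu)3]2-catalysed C-arylation forms C3–C3a and alkoxide addition–elimination forms O1–C7a, closing ring B. C2 comes from asymmetric transfer hydrogenation.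

Key step: step 8

Remark: ketone 7 has the aryl/CH2 pattern of acetophenone, so the (R,R)-catalyst is expected to give the (R)-carbinol; if the sense were reversed, the (S,S)-catalyst would be used.

Step 1
Reactants: 1 3,4-dihydroxybenzaldehyde
Product: 2 3,4-bis(tert-butyldimethylsilyloxy)benzaldehyde
Conditions: TBSCl (2.3 equiv), imidazole, DMF, 0 °C to rt
Reagents that add atoms: tert-butyldimethylsilyl chloride (TBSCl), C[Si](C)(Cl)C(C)(C)C
Why: Imidazole-promoted silylation of both phenols masks the catechol as fluoride-labile ethers that should tolerate the amide bases, the oxidant and the palladium catalyst used later.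

Step 2
Reactants: 3 4-hydroxy-6-methyl-2H-pyran-2-one
Product: 4 6-methyl-4-[2-(trimethylsilyl)ethoxy]-2H-pyran-2-one
Conditions: Me3SiCH2CH2OH, PPh3, DIAD, THF, 0 °C to rt
Reagents that add atoms: 2-(trimethylsilyl)ethanol, C[Si](C)(C)CCO
Why: Mitsunobu etherification of the acidic 4-hydroxyl should give the 4-alkoxy-2-pyranone selectively; the 2-(trimethylsilyl)ethyl group is fluoride-labile and later also serves as the leaving group at C4 of ring C.

Step 3
Reactants: 4 6-methyl-4-[2-(trimethylsilyl)ethoxy]-2H-pyran-2-one; 2 3,4-bis(tert-butyldimethylsilyloxy)benzaldehyde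
Product: 6 rac-6-{2-[3,4-bis(tert-butyldimethylsilyloxy)phenyl]-2-hydroxyethyl}-4-[2-(trimethylsilyl)ethoxy]-2H-pyran-2-one, via lithium dienolate 5 (not isolated)
Conditions: LiN(i-Pr)2 (1.05 equiv), THF, −78 °C; then 2, −78 °C; AcOH quench
Reagents that add atoms: none
Why: Deprotonation of the C6 methyl group (vinylogous to the lactone carbonyl) and aldol addition to the aldehyde at low temperature is the standard entry to 6-(2-aryl-2-hydroxyethyl)-4-alkoxypyranones; the carbinol is formed racemic here and is reset in steps 4 and 5.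

Step 4
Reactants: 6 rac-6-{2-[3,4-bis(tert-butyldimethylsilyloxy)phenyl]-2-hydroxyethyl}-4-[2-(trimethylsilyl)ethoxy]-2H-pyran-2-one
Product: 7 6-{2-[3,4-bis(tert-butyldimethylsilyloxy)phenyl]-2-oxoethyl}-4-[2-(trimethylsilyl)ethoxy]-2H-pyran-2-one
Conditions: Dess–Martin periodinane, CH2Cl2, 0 °C to rt
Reagents that add atoms: none
Why: Dess–Martin oxidation of the benzylic secondary alcohol under neutral conditions should give the aryl ketone without β-elimination to the styrylpyranone.

Step 5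
Reactants: 7 6-{2-[3,4-bis(tert-butyldimethylsilyloxy)phenyl]-2-oxoethyl}-4-[2-(trimethylsilyl)ethoxy]-2H-pyran-2-one
Product: 8 6-{(2R)-2-[3,4-bis(tert-butyldimethylsilyloxy)phenyl]-2-hydroxyethyl}-4-[2-(trimethylsilyl)ethoxy]-2H-pyran-2-one
Conditions: RuCl[(R,R)-TsDPEN](p-cymene) (1 mol%), HCO2H/Et3N (5:2), CH2Cl2, 30 °C
Reagents that add atoms: none
Why: Noyori–Ikariya asymmetric transfer hydrogenation of the aryl ketone; the (R,R)-ligand should deliver hydride to the face that gives the (R)-carbinol, in the sense known for aryl alkyl ketones, which sets C2 of the target.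

Step 6
Reactants: 4 6-methyl-4-[2-(trimethylsilyl)ethoxy]-2H-pyran-2-one
Product: 9 3-bromo-6-methyl-4-[2-(trimethylsilyl)ethoxy]-2H-pyran-2-one
Conditions: NBS, MeCN, 0 °C to rt
Reagents that add atoms: N-bromosuccinimide (NBS), O=C1CCC(=O)N1Br
Why: Electrophilic bromination should occur at C3, the nucleophilic carbon of the 4-alkoxy enol ether next to the lactone carbonyl, the usual site of halogenation of 4-alkoxy-2-pyranones.

Step 7
Reactants: 9 3-bromo-6-methyl-4-[2-(trimethylsilyl)ethoxy]-2H-pyran-2-one; 2 3,4-bis(tert-butyldimethylsilyloxy)benzaldehyde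
Product: 13 3-bromo-6-{(E)-2-[3,4-bis(tert-butyldimethylsilyloxy)phenyl]ethenyl}-4-[2-(trimethylsilyl)ethoxy]-2H-pyran-2-one, via lithium dienolate 10 (not isolated), via lithium aldolate 11 (not isolated), via mesylate 12 (not isolated)
Conditions: LiN(i-Pr)2, THF, −78 °C; 2; MsCl, −78 to 0 °C; DBU, rt
Reagents that add atoms: none
Why: Vinylogous aldol addition of the C6-methyl anion (C3 is blocked by bromine), O-mesylation of the aldolate and E1cB elimination should give the conjugated styrylpyranone with the thermodynamically favoured E geometry.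

Step 8
Reactants: 8 6-{(2R)-2-[3,4-bis(tert-butyldimethylsilyloxy)phenyl]-2-hydroxyethyl}-4-[2-(trimethylsilyl)ethoxy]-2H-pyran-2-one; 13 3-bromo-6-{(E)-2-[3,4-bis(tert-butyldimethylsilyloxy)phenyl]ethenyl}-4-[2-(trimethylsilyl)ethoxy]-2H-pyran-2-one
Product: 16 6-{(2R,3R)-2-[3,4-bis(tert-butyldimethylsilyloxy)phenyl]-6-{(E)-2-[3,4-bis(tert-butyldimethylsilyloxy)phenyl]ethenyl}-4-oxo-2,3-dihydro-4H-furo[3,2-c]pyran-3-yl}-4-[2-(trimethylsilyl)ethoxy]-2H-pyran-2-one, via dimetalated alcohol 14 (not isolated), via open C-arylated alkoxide 15 (not isolated)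
Conditions: LiN(i-Pr)2 (2.1 equiv), THF, −78 °C; ZnCl2 (2.2 equiv), −78 to 0 °C; 13, Pd[P(t-Bu)3]2 (5 mol%), 25 to 55 °C
Reagents that add atoms: none
Why: LiN(i-Pr)2 removes the O–H and then one C–H next to ring A of 8, giving a Fráter–Seebach-type alkoxide/dienolate 14 that is transmetalated to zinc; zerovalent palladium inserts into the C3–Br bond of 13 and Negishi-type α-arylation forms the C3–C3a bond (15), after which the zinc alkoxide adds to C4 of the same pyranone and expels 2-(trimethylsilyl)ethoxide, forming O1–C7a. The closest known reaction types are the palladium-catalysed α-arylation of zinc enolates and the tandem enolate C-arylation/O-arylation of 1,2-dihaloarenes that gives benzofurans, run here with an sp3 alkoxide so that the dihydrofuran oxidation level is kept. Ring B is closed by intramolecular addition–elimination at a vinylogous ester carbon, a five-membered closure of the kind used in SNAr routes to 2,3-dihydrobenzofurans. C2 (R) is carried over unchanged from 8 because the oxygen is joined to an sp2 carbon and the benzylic C–O bond is never broken; C3 is set under thermodynamic control, its C–H between rings A and C being acidic enough to equilibrate in the basic medium to the trans (3R) isomer. The step needs carbon at C3a and oxygen at C7a: palladium can only enter at the C–Br bond, the alkoxy-bearing C4 is inert to palladium but is the one position open to addition–elimination, and the dienolate reacts at its exocyclic carbon because only that restores ring A; the expelled alkoxide is the same group that protects ring A, so any alkoxy exchange is degenerate.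

Step 9
Reactants: 16 6-{(2R,3R)-2-[3,4-bis(tert-butyldimethylsilyloxy)phenyl]-6-{(E)-2-[3,4-bis(tert-butyldimethylsilyloxy)phenyl]ethenyl}-4-oxo-2,3-dihydro-4H-furo[3,2-c]pyran-3-yl}-4-[2-(trimethylsilyl)ethoxy]-2H-pyran-2-one
Product: 17 6-{(2R,3R)-2-(3,4-dihydroxyphenyl)-6-[(E)-2-(3,4-dihydroxyphenyl)ethenyl]-4-oxo-2,3-dihydro-4H-furo[3,2-c]pyran-3-yl}-4-hydroxy-2H-pyran-2-one (target)
Conditions: TBAF, AcOH (0.5 equiv per fluoride), THF, 0 °C to rt, argon
Reagents that add atoms: none
Why: Fluoride should cleave the four aryl silyl ethers and fragment the 2-(trimethylsilyl)ethyl vinylogous ester in one operation, the acetic acid buffer keeps the catechols from oxidising as phenolates, and neither stereocentre is touched.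

Compound list
1 | 3,4-dihydroxybenzaldehyde | O=Cc1ccc(O)c(O)c1 | starting material
2 | 3,4-bis(tert-butyldimethylsilyloxy)benzaldehyde | O=Cc1ccc(O[Si](C)(C)C(C)(C)C)c(O[Si](C)(C)C(C)(C)C)c1 | intermediate
3 | 4-hydroxy-6-methyl-2H-pyran-2-one | Cc1cc(O)cc(=O)o1 | starting material
4 | 6-methyl-4-[2-(trimethylsilyl)ethoxy]-2H-pyran-2-one | Cc1cc(OCC[Si](C)(C)C)cc(=O)o1 | intermediate
5 | lithium dienolate of 4, drawn as the 6-(lithiomethyl) form (not isolated) | [Li]Cc1cc(OCC[Si](C)(C)C)cc(=O)o1 | intermediate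
6 | rac-6-{2-[3,4-bis(tert-butyldimethylsilyloxy)phenyl]-2-hydroxyethyl}-4-[2-(trimethylsilyl)ethoxy]-2H-pyran-2-one | OC(Cc1cc(OCC[Si](C)(C)C)cc(=O)o1)c1ccc(O[Si](C)(C)C(C)(C)C)c(O[Si](C)(C)C(C)(C)C)c1 | intermediate
7 | 6-{2-[3,4-bis(tert-butyldimethylsilyloxy)phenyl]-2-oxoethyl}-4-[2-(trimethylsilyl)ethoxy]-2H-pyran-2-one | O=C(Cc1cc(OCC[Si](C)(C)C)cc(=O)o1)c1ccc(O[Si](C)(C)C(C)(C)C)c(O[Si](C)(C)C(C)(C)C)c1 | intermediate
8 | 6-{(2R)-2-[3,4-bis(tert-butyldimethylsilyloxy)phenyl]-2-hydroxyethyl}-4-[2-(trimethylsilyl)ethoxy]-2H-pyran-2-one | O[C@H](Cc1cc(OCC[Si](C)(C)C)cc(=O)o1)c1ccc(O[Si](C)(C)C(C)(C)C)c(O[Si](C)(C)C(C)(C)C)c1 | intermediate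
9 | 3-bromo-6-methyl-4-[2-(trimethylsilyl)ethoxy]-2H-pyran-2-one | Cc1cc(OCC[Si](C)(C)C)c(Br)c(=O)o1 | intermediate
10 | lithium dienolate of 9, drawn as the 6-(lithiomethyl) form (not isolated) | [Li]Cc1cc(OCC[Si](C)(C)C)c(Br)c(=O)o1 | intermediate
11 | racemic lithium aldolate from 10 and 2: lithium 1-[3,4-bis(tert-butyldimethylsilyloxy)phenyl]-2-{5-bromo-6-oxo-4-[2-(trimethylsilyl)ethoxy]-6H-pyran-2-yl}ethoxide (not isolated) | [Li]OC(Cc1cc(OCC[Si](C)(C)C)c(Br)c(=O)o1)c1ccc(O[Si](C)(C)C(C)(C)C)c(O[Si](C)(C)C(C)(C)C)c1 | intermediate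
12 | racemic methanesulfonate of the aldol adduct (not isolated) | CS(=O)(=O)OC(Cc1cc(OCC[Si](C)(C)C)c(Br)c(=O)o1)c1ccc(O[Si](C)(C)C(C)(C)C)c(O[Si](C)(C)C(C)(C)C)c1 | intermediate
13 | 3-bromo-6-{(E)-2-[3,4-bis(tert-butyldimethylsilyloxy)phenyl]ethenyl}-4-[2-(trimethylsilyl)ethoxy]-2H-pyran-2-one | O=c1oc(/C=C/c2ccc(O[Si](C)(C)C(C)(C)C)c(O[Si](C)(C)C(C)(C)C)c2)cc(OCC[Si](C)(C)C)c1Br | intermediate
14 | O,C-dimetalated 8, drawn as the dilithium species before transmetalation to zinc (not isolated) | [Li]O[C@H](C([Li])c1cc(OCC[Si](C)(C)C)cc(=O)o1)c1ccc(O[Si](C)(C)C(C)(C)C)c(O[Si](C)(C)C(C)(C)C)c1 | intermediate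
15 | open C-arylated intermediate, present as its zinc alkoxide and drawn as the alcohol, epimeric at the new C–H: 3-{(2R)-2-[3,4-bis(tert-butyldimethylsilyloxy)phenyl]-2-hydroxy-1-{6-oxo-4-[2-(trimethylsilyl)ethoxy]-6H-pyran-2-yl}ethyl}-6-{(E)-2-[3,4-bis(tert-butyldimethylsilyloxy)phenyl]ethenyl}-4-[2-(trimethylsilyl)ethoxy]-2H-pyran-2-one (not isolated) | O=c1oc(/C=C/c2ccc(O[Si](C)(C)C(C)(C)C)c(O[Si](C)(C)C(C)(C)C)c2)cc(OCC[Si](C)(C)C)c1C(c1cc(OCC[Si](C)(C)C)cc(=O)o1)[C@@H](O)c1ccc(O[Si](C)(C)C(C)(C)C)c(O[Si](C)(C)C(C)(C)C)c1 | intermediate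
16 | 6-{(2R,3R)-2-[3,4-bis(tert-butyldimethylsilyloxy)phenyl]-6-{(E)-2-[3,4-bis(tert-butyldimethylsilyloxy)phenyl]ethenyl}-4-oxo-2,3-dihydro-4H-furo[3,2-c]pyran-3-yl}-4-[2-(trimethylsilyl)ethoxy]-2H-pyran-2-one | O=c1cc(OCC[Si](C)(C)C)cc([C@@H]2c3c(cc(/C=C/c4ccc(O[Si](C)(C)C(C)(C)C)c(O[Si](C)(C)C(C)(C)C)c4)oc3=O)O[C@H]2c2ccc(O[Si](C)(C)C(C)(C)C)c(O[Si](C)(C)C(C)(C)C)c2)o1 | intermediate
17 | 6-{(2R,3R)-2-(3,4-dihydroxyphenyl)-6-[(E)-2-(3,4-dihydroxyphenyl)ethenyl]-4-oxo-2,3-dihydro-4H-furo[3,2-c]pyran-3-yl}-4-hydroxy-2H-pyran-2-one | O=c1cc(O)cc([C@@H]2c3c(cc(/C=C/c4ccc(O)c(O)c4)oc3=O)O[C@H]2c2ccc(O)c(O)c2)o1 | target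

Total step count: 9
Longest linear sequence: 6 steps (steps 1, 3, 4, 5, 8, 9 from 1; equally steps 2, 3, 4, 5, 8, 9 from 3)

Steps most likely to fail

Step 8. What may go wrong: reversible aldol cleavage of the metal aldolate before ring closure (erosion of the C2 configuration), loss of the β-oxygen from the C-metalated fragment to give the styrylpyranone, attack of the alkoxide on the lactone carbonyl instead of C4, or a ring closure too slow to compete. The fallback sets out from 8 and comes back at 16. The hydroxyl of 8 is masked with TESOTf and 2,6-lutidine as the O-triethylsilyl ether F1. Mono-deprotonation (LiN(i-Pr)2, 1.1 equiv, then ZnCl2) and coupling with 13 under Pd[P(t-Bu)3]2 should give the C-arylated silyl ether F2 with no aldolate present during C–C bond formation. PPTS in MeOH removes only the triethylsilyl group to give the open alcohol 15, now isolated, and Cs2CO3 in MeCN at rt closes ring B by addition–elimination to give 16.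

Step 5. What may go wrong: slow or poorly face-selective hydride transfer because ketone 7 is largely enolised toward ring A. The fallback sets out from 6 and comes back at 8, leaving out steps 4 and 5. Racemic 6 is resolved by lipase-catalysed acylation (Burkholderia cepacia lipase, vinyl acetate, MTBE, 30 °C), which by the usual empirical rule for secondary aryl carbinols should acylate the (R)-enantiomer to the (R)-acetate F3. After separation from the unreacted (S)-alcohol, F3 is deacylated under neutral conditions (Candida antarctica lipase B, n-BuOH, MTBE) to give 8, so that no base can trigger β-elimination.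

Step 9. What may go wrong: air oxidation of the catecholates or base-induced opening or epimerisation of ring B at C3 under fluoride, and incomplete cleavage of the vinylogous ester in the buffered medium. The fallback sets out from 16 and comes back at 17, with two acidic stages in place of one basic one. TFA in CH2Cl2 at 0 °C cleaves the 2-(trimethylsilyl)ethyl group first to give the ring-A pyranol F4 with the four aryl silyl ethers intact. HF·pyridine in THF/pyridine at 0 °C then removes the silyl ethers to give 17.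

Further compounds
F1 | step 8 | 6-{(2R)-2-[3,4-bis(tert-butyldimethylsilyloxy)phenyl]-2-(triethylsilyloxy)ethyl}-4-[2-(trimethylsilyl)ethoxy]-2H-pyran-2-one | CC[Si](CC)(CC)O[C@H](Cc1cc(OCC[Si](C)(C)C)cc(=O)o1)c1ccc(O[Si](C)(C)C(C)(C)C)c(O[Si](C)(C)C(C)(C)C)c1
F2 | step 8 | 3-{(2R)-2-[3,4-bis(tert-butyldimethylsilyloxy)phenyl]-1-{6-oxo-4-[2-(trimethylsilyl)ethoxy]-6H-pyran-2-yl}-2-(triethylsilyloxy)ethyl}-6-{(E)-2-[3,4-bis(tert-butyldimethylsilyloxy)phenyl]ethenyl}-4-[2-(trimethylsilyl)ethoxy]-2H-pyran-2-one (epimers at C1 of the ethyl chain) | O=c1oc(/C=C/c2ccc(O[Si](C)(C)C(C)(C)C)c(O[Si](C)(C)C(C)(C)C)c2)cc(OCC[Si](C)(C)C)c1C(c1cc(OCC[Si](C)(C)C)cc(=O)o1)[C@@H](O[Si](CC)(CC)CC)c1ccc(O[Si](C)(C)C(C)(C)C)c(O[Si](C)(C)C(C)(C)C)c1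
F3 | step 5 | (1R)-1-[3,4-bis(tert-butyldimethylsilyloxy)phenyl]-2-{6-oxo-4-[2-(trimethylsilyl)ethoxy]-6H-pyran-2-yl}ethyl acetate | CC(=O)O[C@H](Cc1cc(OCC[Si](C)(C)C)cc(=O)o1)c1ccc(O[Si](C)(C)C(C)(C)C)c(O[Si](C)(C)C(C)(C)C)c1
F4 | step 9 | 6-{(2R,3R)-2-[3,4-bis(tert-butyldimethylsilyloxy)phenyl]-6-{(E)-2-[3,4-bis(tert-butyldimethylsilyloxy)phenyl]ethenyl}-4-oxo-2,3-dihydro-4H-furo[3,2-c]pyran-3-yl}-4-hydroxy-2H-pyran-2-one | O=c1cc(O)cc([C@@H]2c3c(cc(/C=C/c4ccc(O[Si](C)(C)C(C)(C)C)c(O[Si](C)(C)C(C)(C)C)c4)oc3=O)O[C@H]2c2ccc(O[Si](C)(C)C(C)(C)C)c(O[Si](C)(C)C(C)(C)C)c2)o1
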